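**Strategy.** The route rests on cutting the bond between C1 of the central guaiacyl ring and C2 of the cis-fused 3,7-dioxabicyclo[3.3.0]octane core. C2 sits next to ring oxygen O3, so it can be held as an anomeric sulfone and released as an oxocarbenium ion; the cup shape of the two fused tetrahydrofuran rings leaves only the convex face open. In one operation an arylzinc carrying the complete, protected threo 8-O-4' glycerol unit is joined to this bicyclic ion, forming the aryl–C2 bond and setting C2 exo. The precursors are a tris-silylated aryl bromide from an Evans aldol and a sulfonyl acetal built from one catalytically set stereocenter.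

Key step: step 12

Remark: (R)-4-benzyl-3-(chloroacetyl)oxazolidin-2-one and potassium vinyltrifluoroborate are taken as purchasable; compound 16 is carried as both carbinol epimers because that centre is reset through a planar cation in step 9. TBS = tert-butyldimethylsilyl.

Step 1
Reactants: 1 vanillin
Product: 2 4-(TBSO)-3-methoxybenzaldehyde
Conditions: TBSCl, imidazole, DMF, rt
Reagents that add atoms: tert-butyldimethylsilyl chloride, CC(C)(C)[Si](C)(C)Cl
Why: Imidazole-promoted O-silylation masks the phenol for the later enolborane and organolithium chemistry; no stereocenter is involved.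

Step 2
Reactants: 3 4-bromo-2-methoxyphenol; 4 (R)-4-benzyl-3-(chloroacetyl)oxazolidin-2-one
Product: 5 (R)-4-benzyl-3-[2-(4-bromo-2-methoxyphenoxy)acetyl]oxazolidin-2-one
Conditions: K2CO3, NaI (cat.), MeCN, 40 °C
Reagents that add atoms: none
Why: Williamson ether synthesis with Finkelstein activation; the α-halo imide is a fast SN2 partner for the phenoxide, so substitution should outrun acyl transfer.

Step 3
Reactants: 5 aryloxyacetyl imide; 2 4-(TBSO)-3-methoxybenzaldehyde
Product: 7 (R)-4-benzyl-3-[(2R,3S)-2-(4-bromo-2-methoxyphenoxy)-3-{4-(TBSO)-3-methoxyphenyl}-3-hydroxypropanoyl]oxazolidin-2-one, via boron Z-enolate 6 (not isolated)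
Conditions: Bu2BOTf, iPr2NEt, CH2Cl2, 0 °C; then 2, −78 → 0 °C; pH 7 buffer, MeOH, H2O2, 0 °C
Reagents that add atoms: none
Why: Evans syn-aldol reaction; the Z-boron enolate reacts through a Zimmerman–Traxler chair whose face is chosen by the (R)-benzyl auxiliary, which should set both carbinol and aryloxy centres as the syn (threo) pair.

Step 4
Reactants: 7 aldol adduct
Product: 8 (1S,2S)-2-(4-bromo-2-methoxyphenoxy)-1-{4-(TBSO)-3-methoxyphenyl}propane-1,3-diol
Conditions: LiBH4, THF/MeOH, 0 °C
Reagents that add atoms: none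
Why: Reductive cleavage of the N-acyl oxazolidinone (hydride attack at the exocyclic carbonyl) frees the primary alcohol and the auxiliary without touching either stereocenter.

Step 5
Reactants: 8 diol
Product: 9 4-bromo-1-{[(1S,2S)-1,3-bis(TBSO)-1-{4-(TBSO)-3-methoxyphenyl}propan-2-yl]oxy}-2-methoxybenzene
Conditions: TBSOTf, 2,6-lutidine, CH2Cl2, −78 → 0 °C
Reagents that add atoms: tert-butyldimethylsilyl triflate, CC(C)(C)[Si](C)(C)OS(=O)(=O)C(F)(F)F
Why: Silylation of both hydroxyls removes every acidic proton so that the bromide can later be converted into an organometallic reagent.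

Step 6
Reactants: 10 syringaldehyde
Product: 11 4-(TBSO)-3,5-dimethoxybenzaldehyde
Conditions: TBSCl, imidazole, DMF, rt
Reagents that add atoms: tert-butyldimethylsilyl chloride, CC(C)(C)[Si](C)(C)Cl
Why: O-silylation of the hindered phenol protects it through the enolate, hydride and organozinc steps.

Step 7
Reactants: 12 2(5H)-furanone; 13 potassium vinyltrifluoroborate
Product: 14 (R)-4-vinyldihydrofuran-2(3H)-one
Conditions: [Rh(cod)2]PF6 (3 mol %), (R)-BINAP, toluene/H2O, 105 °C
Reagents that add atoms: none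
Why: Hayashi–Miyaura asymmetric conjugate addition; the vinylrhodium species inserts the enoate on the face left open by (R)-BINAP, which by the usual facial model should give the (R)-lactone, the single stereocenter set by catalysis.

Step 8
Reactants: 14 (R)-4-vinyldihydrofuran-2(3H)-one; 11 4-(TBSO)-3,5-dimethoxybenzaldehyde
Product: 16 (3R,4S)-3-[{4-(TBSO)-3,5-dimethoxyphenyl}(hydroxy)methyl]-4-vinyldihydrofuran-2(3H)-one (both carbinol epimers), via lithium enolate 15 (not isolated)
Conditions: LiN(iPr)2, THF, −78 °C; then 11, −78 °C; NH4Cl quench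
Reagents that add atoms: none
Why: Lactone enolate aldol addition; the aldehyde approaches anti to the β-vinyl group, so the 3,4-trans relationship is relayed from C4, while the carbinol centre is left uncontrolled on purpose.

Step 9
Reactants: 16 aldol lactone
Product: 18 [(2R,3S,4S)-2-{4-(TBSO)-3,5-dimethoxyphenyl}-4-vinyltetrahydrofuran-3-yl]methanol, via triol 17 (not isolated)
Conditions: LiBH4, THF, 0 °C → rt; acetone quench; then 1 M aq. HCl, rt, same flask
Reagents that add atoms: none
Why: Hydride reduction of the lactone followed by SN1 cyclodehydration; the para-silyloxybenzylic cation is captured by the only hydroxyl able to close a five-membered ring (5-exo), with the aryl group settling trans to the neighbouring hydroxymethyl group.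

Step 10
Reactants: 18 vinyl tetrahydrofuran alcohol
Product: 20 (1S,5S,6R)-6-{4-(TBSO)-3,5-dimethoxyphenyl}-3,7-dioxabicyclo[3.3.0]octan-2-ol (anomers), via hydroxy aldehyde 19 (not isolated)
Conditions: OsO4 (cat.), NaIO4, 2,6-lutidine, dioxane/H2O, rt
Reagents that add atoms: osmium tetroxide, O=[Os](=O)(=O)=O; sodium periodate, [Na+].[O-]I(=O)(=O)=O
Why: Lemieux–Johnson oxidation cleaves the vinyl group to the aldehyde, which is cis to the hydroxymethyl group and should close at once to the cis-fused lactol.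

Step 11
Reactants: 20 lactol
Product: 21 (1S,5S,6R)-6-{4-(TBSO)-3,5-dimethoxyphenyl}-2-(phenylsulfonyl)-3,7-dioxabicyclo[3.3.0]octane (anomers)
Conditions: PhSO2H, CaCl2, CH2Cl2, rt
Reagents that add atoms: benzenesulfinic acid, OS(=O)c1ccccc1
Why: Acid-catalysed anomeric substitution; the lactol ionises to the oxocarbenium ion and is S-alkylated by the sulfinate to give a stable, storable anomeric sulfone.

Step 12
Reactants: 9 tris-silylated aryl bromide; 21 anomeric sulfone
Product: 24 4-[(1S,2R,5S,6R)-6-{4-(TBSO)-3,5-dimethoxyphenyl}-3,7-dioxabicyclo[3.3.0]octan-2-yl]-1-{[(1S,2S)-1,3-bis(TBSO)-1-{4-(TBSO)-3-methoxyphenyl}propan-2-yl]oxy}-2-methoxybenzene, via aryllithium 22 (not isolated), via arylzinc bromide 23 (not isolated)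
Conditions: 9, n-BuLi, THF, −78 °C; ZnBr2, −78 → 0 °C; then 21, THF, 0 °C → rt
Reagents that add atoms: none
Why: ZnBr2 assists loss of benzenesulfinate from 21 to give the bicyclic oxocarbenium ion at C2 (O3=C2), and the aryl group is transferred from zinc in 23 to this carbon, so the two halves are joined in one C(sp2)–C(sp3) bond-forming event. The closest known reaction type is the substitution of 2-(arylsulfonyl) cyclic ethers by organozinc reagents, a C-glycosylation-type anomeric arylation. No ring is closed. The new stereocenter C2 is set by the substrate: the cis-fused bicycle is cup-shaped, so the nucleophile should enter on the convex face, anti to the C1–C8 bond, which places the aryl group exo (H-2 trans to H-1) as the 2,6-diexo target requires. The step needs facial selectivity and C-arylation in preference to proton loss to the enol ether or ionisation of the C6 benzylic ether; the mild Lewis acid, the non-basic arylzinc and the far greater lability of the α-sulfonyl acetal should secure this, and the bromine position in 9 fixes the site on the arene.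

Step 13
Reactants: 24 tetrasilyl ether
Product: 25 (1S,2S)-1-(4-hydroxy-3-methoxyphenyl)-2-{4-[(1S,2R,5S,6R)-6-(4-hydroxy-3,5-dimethoxyphenyl)-3,7-dioxabicyclo[3.3.0]octan-2-yl]-2-methoxyphenoxy}propane-1,3-diol
Conditions: Bu4NF, AcOH, THF, 0 °C → rt
Reagents that add atoms: none
Why: Fluoride-mediated desilylation should remove all four silyl ethers in one operation, with acetic acid buffering the phenoxides so that the para-hydroxybenzylic alcohol and the furofuran are left intact.

**Compound list**

1 | vanillin | COc1cc(C=O)ccc1O | starting material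
2 | 4-[(tert-butyldimethylsilyl)oxy]-3-methoxybenzaldehyde | COc1cc(C=O)ccc1O[Si](C)(C)C(C)(C)C | intermediate
3 | 4-bromo-2-methoxyphenol | COc1cc(Br)ccc1O | starting material
4 | (R)-4-benzyl-3-(chloroacetyl)oxazolidin-2-one | ClCC(=O)N1[C@H](Cc2ccccc2)COC1=O | starting material
5 | (R)-4-benzyl-3-[2-(4-bromo-2-methoxyphenoxy)acetyl]oxazolidin-2-one | COc1cc(Br)ccc1OCC(=O)N1[C@H](Cc2ccccc2)COC1=O | intermediate
6 | dibutylboron Z-enolate of 5 (not isolated) | COc1cc(Br)ccc1O/C=C(\OB(CCCC)CCCC)N1[C@H](Cc2ccccc2)COC1=O | intermediate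
7 | (R)-4-benzyl-3-[(2R,3S)-2-(4-bromo-2-methoxyphenoxy)-3-{4-[(tert-butyldimethylsilyl)oxy]-3-methoxyphenyl}-3-hydroxypropanoyl]oxazolidin-2-one | COc1cc([C@H](O)[C@H](C(=O)N2[C@H](Cc3ccccc3)COC2=O)Oc2ccc(Br)cc2OC)ccc1O[Si](C)(C)C(C)(C)C | intermediate
8 | (1S,2S)-2-(4-bromo-2-methoxyphenoxy)-1-{4-[(tert-butyldimethylsilyl)oxy]-3-methoxyphenyl}propane-1,3-diol | COc1cc([C@H](O)[C@H](CO)Oc2ccc(Br)cc2OC)ccc1O[Si](C)(C)C(C)(C)C | intermediate
9 | 4-bromo-1-{[(1S,2S)-1,3-bis[(tert-butyldimethylsilyl)oxy]-1-{4-[(tert-butyldimethylsilyl)oxy]-3-methoxyphenyl}propan-2-yl]oxy}-2-methoxybenzene | COc1cc([C@H](O[Si](C)(C)C(C)(C)C)[C@H](CO[Si](C)(C)C(C)(C)C)Oc2ccc(Br)cc2OC)ccc1O[Si](C)(C)C(C)(C)C | intermediate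
10 | syringaldehyde | COc1cc(C=O)cc(OC)c1O | starting material
11 | 4-[(tert-butyldimethylsilyl)oxy]-3,5-dimethoxybenzaldehyde | COc1cc(C=O)cc(OC)c1O[Si](C)(C)C(C)(C)C | intermediate
12 | 2(5H)-furanone | O=C1OCC=C1 | starting material
13 | potassium vinyltrifluoroborate | [K+].C=C[B-](F)(F)F | starting material
14 | (R)-4-vinyldihydrofuran-2(3H)-one | C=C[C@H]1CC(=O)OC1 | intermediate
15 | lithium enolate of 14 (not isolated) | [Li]OC1=C[C@H](C=C)CO1 | intermediate
16 | (3R,4S)-3-[{4-[(tert-butyldimethylsilyl)oxy]-3,5-dimethoxyphenyl}(hydroxy)methyl]-4-vinyldihydrofuran-2(3H)-one, both carbinol epimers | O=C1OC[C@@H](C=C)[C@@H]1C(O)c1cc(OC)c(O[Si](C)(C)C(C)(C)C)c(OC)c1 | intermediate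
17 | (2S,3S)-2-[{4-[(tert-butyldimethylsilyl)oxy]-3,5-dimethoxyphenyl}(hydroxy)methyl]-3-vinylbutane-1,4-diol, both carbinol epimers (not isolated) | OC[C@H]([C@H](C=C)CO)C(O)c1cc(OC)c(O[Si](C)(C)C(C)(C)C)c(OC)c1 | intermediate
18 | [(2R,3S,4S)-2-{4-[(tert-butyldimethylsilyl)oxy]-3,5-dimethoxyphenyl}-4-vinyltetrahydrofuran-3-yl]methanol | OC[C@@H]1[C@H](C=C)CO[C@H]1c1cc(OC)c(O[Si](C)(C)C(C)(C)C)c(OC)c1 | intermediate
19 | (3S,4S,5R)-5-{4-[(tert-butyldimethylsilyl)oxy]-3,5-dimethoxyphenyl}-4-(hydroxymethyl)tetrahydrofuran-3-carbaldehyde (not isolated) | O=C[C@@H]1CO[C@@H](c2cc(OC)c(O[Si](C)(C)C(C)(C)C)c(OC)c2)[C@@H]1CO | intermediate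
20 | (1S,5S,6R)-6-{4-[(tert-butyldimethylsilyl)oxy]-3,5-dimethoxyphenyl}-3,7-dioxabicyclo[3.3.0]octan-2-ol, anomers | OC1OC[C@@H]2[C@H]1CO[C@H]2c1cc(OC)c(O[Si](C)(C)C(C)(C)C)c(OC)c1 | intermediate
21 | (1S,5S,6R)-6-{4-[(tert-butyldimethylsilyl)oxy]-3,5-dimethoxyphenyl}-2-(phenylsulfonyl)-3,7-dioxabicyclo[3.3.0]octane, anomers | O=S(=O)(c1ccccc1)C1OC[C@@H]2[C@H]1CO[C@H]2c1cc(OC)c(O[Si](C)(C)C(C)(C)C)c(OC)c1 | intermediate
22 | aryllithium from 9 (not isolated) | COc1cc([C@H](O[Si](C)(C)C(C)(C)C)[C@H](CO[Si](C)(C)C(C)(C)C)Oc2ccc([Li])cc2OC)ccc1O[Si](C)(C)C(C)(C)C | intermediate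
23 | arylzinc bromide from 9 (not isolated) | COc1cc([C@H](O[Si](C)(C)C(C)(C)C)[C@H](CO[Si](C)(C)C(C)(C)C)Oc2ccc([Zn]Br)cc2OC)ccc1O[Si](C)(C)C(C)(C)C | intermediate
24 | 4-[(1S,2R,5S,6R)-6-{4-[(tert-butyldimethylsilyl)oxy]-3,5-dimethoxyphenyl}-3,7-dioxabicyclo[3.3.0]octan-2-yl]-1-{[(1S,2S)-1,3-bis[(tert-butyldimethylsilyl)oxy]-1-{4-[(tert-butyldimethylsilyl)oxy]-3-methoxyphenyl}propan-2-yl]oxy}-2-methoxybenzene | COc1cc([C@H](O[Si](C)(C)C(C)(C)C)[C@H](CO[Si](C)(C)C(C)(C)C)Oc2ccc([C@@H]3OC[C@@H]4[C@H]3CO[C@H]4c3cc(OC)c(O[Si](C)(C)C(C)(C)C)c(OC)c3)cc2OC)ccc1O[Si](C)(C)C(C)(C)C | intermediate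
25 | (1S,2S)-1-(4-hydroxy-3-methoxyphenyl)-2-{4-[(1S,2R,5S,6R)-6-(4-hydroxy-3,5-dimethoxyphenyl)-3,7-dioxabicyclo[3.3.0]octan-2-yl]-2-methoxyphenoxy}propane-1,3-diol | COc1cc([C@H](O)[C@H](CO)Oc2ccc([C@@H]3OC[C@@H]4[C@H]3CO[C@H]4c3cc(OC)c(O)c(OC)c3)cc2OC)ccc1O | target

**Step count.** Total: 13 steps. Longest linear sequence: 7 steps (steps 7, 8, 9, 10, 11, 12, 13, from 2(5H)-furanone).

**Steps most likely to fail**

1. Step 12. The oxocarbenium ion may lose a proton to the bicyclic enol ether, or the bulky arylzinc may transfer so slowly that concave-face attack or ionisation at the C6 benzylic ether competes (poor facial selectivity, decomposition). The fallback sets out from lactol 20 (with bromide 9) and comes back at 24. Lactol 20 is deprotonated with i-PrMgCl and the aryllithium 22 made from 9 with n-BuLi is added to its open aldehyde form, which should give the benzylic diol F1 as both carbinol epimers. Catalytic camphorsulfonic acid in CH2Cl2 at 0 °C then ionises the para-alkoxybenzylic alcohol, and the neighbouring hydroxymethyl oxygen closes the second tetrahydrofuran ring by 5-exo capture of the cation. The exo-aryl isomer is expected to be favoured kinetically and on equilibration, giving 24.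

2. Step 7. Protodeboronation of the vinylborate may outrun insertion into the small five-membered lactone, and facial discrimination on this substrate may be low. The fallback sets out from 12 and comes back at 14. Copper-catalysed conjugate addition of vinylmagnesium bromide (CuI, Me3SiCl, THF, −78 °C) should give racemic 4-vinyldihydrofuran-2(3H)-one F2. Aminolysis with (S)-1-phenylethylamine gives two diastereomeric hydroxy amides, which are separated by crystallisation or chromatography to leave the (3R)-hydroxy amide F3. Acid-mediated relactonisation (aq. H2SO4, dioxane, reflux) releases the amine and returns 14.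

3. Step 9. The β-alkoxide may fragment by retro-aldol reaction under the hydride, borane liberated on acidification may hydroborate the vinyl group, and ring closure in the aqueous one-flask medium may be incomplete. The fallback sets out from 16 and comes back at 18. The carbinol is capped (Et3SiOTf, 2,6-lutidine) as the triethylsilyl ether F4. The lactone is reduced with i-Bu2AlH in CH2Cl2 to the isolated diol F5, with no free β-alkoxide and no borane present. Camphorsulfonic acid in CH2Cl2/MeOH then cleaves the silyl ether and closes the ring through the same benzylic cation, giving 18.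

**Further compounds**

F1 | step 12 | [(3S,4S,5R)-5-{4-[(tert-butyldimethylsilyl)oxy]-3,5-dimethoxyphenyl}-4-(hydroxymethyl)tetrahydrofuran-3-yl](4-{[(1S,2S)-1,3-bis[(tert-butyldimethylsilyl)oxy]-1-{4-[(tert-butyldimethylsilyl)oxy]-3-methoxyphenyl}propan-2-yl]oxy}-3-methoxyphenyl)methanol, both carbinol epimers | COc1cc([C@H](O[Si](C)(C)C(C)(C)C)[C@H](CO[Si](C)(C)C(C)(C)C)Oc2ccc(C(O)[C@@H]3CO[C@@H](c4cc(OC)c(O[Si](C)(C)C(C)(C)C)c(OC)c4)[C@@H]3CO)cc2OC)ccc1O[Si](C)(C)C(C)(C)C
F2 | step 7 | racemic 4-vinyldihydrofuran-2(3H)-one | C=CC1CC(=O)OC1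
F3 | step 7 | (R)-3-(hydroxymethyl)-N-[(S)-1-phenylethyl]pent-4-enamide | C=C[C@H](CO)CC(=O)N[C@@H](C)c1ccccc1
F4 | step 9 | (3R,4S)-3-[{4-[(tert-butyldimethylsilyl)oxy]-3,5-dimethoxyphenyl}(triethylsilyloxy)methyl]-4-vinyldihydrofuran-2(3H)-one, both carbinol epimers | O=C1OC[C@@H](C=C)[C@@H]1C(O[Si](CC)(CC)CC)c1cc(OC)c(O[Si](C)(C)C(C)(C)C)c(OC)c1
F5 | step 9 | (2S,3S)-2-[{4-[(tert-butyldimethylsilyl)oxy]-3,5-dimethoxyphenyl}(triethylsilyloxy)methyl]-3-vinylbutane-1,4-diol, both carbinol epimers | OC[C@H]([C@H](C=C)CO)C(O[Si](CC)(CC)CC)c1cc(OC)c(O[Si](C)(C)C(C)(C)C)c(OC)c1
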